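**Retrosynthetic overview**

1. Numbering (eremophilane): ring A = C1–C5 and C10, ring B = C5–C10; C14 = methyl on C5, C15 = methyl on C4, C11 = carbinol carbon on C7; β = the face of C14.
2. Feature: ring B is a cyclohexa-2,5-dienone (C6=C7–C8(=O)–C9=C10) whose only sp3 atom, quaternary C5, is para to C8. This is the pattern of a benzene ring reduced 1,4 and alkylated at the ipso carbon, so C5–C14 is cut by reductive methylation of a 2-(but-3-enyl)benzamide of (S)-2-(methoxymethyl)pyrrolidine. Ring B is therefore formed first, as the arene.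
3. Ring A is formed second: the amide carbon becomes C4 (methyl ketone, then methylenation) and ring-closing metathesis with the butenyl chain closes C3=C4. C8 is oxidised to the dienone, and epoxidation with a Meinwald shift puts a ketone at C3, with C4 equilibrated cis to C14.
4. C7–C11: iodination at C7, reduction to the C8 dienol, iodine–lithium exchange and addition to acetone, then reoxidation at C8.
5. C3–O ester last: Mitsunobu inversion of the axial 3β-alcohol with (Z)-2-methyl-3-(methylsulfanyl)prop-2-enoic acid, made from prop-2-yn-1-ol by anti-carbomagnesiation/iodination, oxidation and C–S coupling.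

Key step: step 3

Assumption: the (S)-auxiliary is taken to steer MeI to the enolate face that gives the (1S) quaternary carbon of the diene amide (C5 of the target); this sense is not certain for this ortho chain and must be checked on the diene amide before it is carried on.

**Route**

Step 1
Reactants: 1 2-methylbenzoic acid; 2 allyl bromide
Product: 4 2-(but-3-en-1-yl)benzoic acid, via dilithium toluate dianion 3 (not isolated)
Conditions: LiN(i-Pr)2 (2.2 equiv), THF, −78 → 0 °C; then 2, −78 °C → rt; aq. HCl
Reagents that add atoms: none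
Why: Lateral lithiation: the lithium carboxylate directs LiN(i-Pr)2 to the ortho methyl group, and the benzylic carbanion of the dianion is alkylated by allyl bromide (SN2), the carboxylate oxygen being far less nucleophilic.

Step 2
Reactants: 4 2-(but-3-en-1-yl)benzoic acid; 5 (S)-2-(methoxymethyl)pyrrolidine
Product: 7 [2-(but-3-en-1-yl)phenyl][(2S)-2-(methoxymethyl)pyrrolidin-1-yl]methanone, via 2-(but-3-en-1-yl)benzoyl chloride 6 (not isolated)
Conditions: (COCl)2, DMF (cat.), CH2Cl2, 0 °C → rt; concentrate; then 5, Et3N, CH2Cl2, 0 °C → rt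
Reagents that add atoms: none
Why: Acid chloride formation followed by N-acylation of the secondary amine (amide coupling); the stereocentre of the auxiliary is not involved.

Step 3
Reactants: 7 [2-(but-3-en-1-yl)phenyl][(2S)-2-(methoxymethyl)pyrrolidin-1-yl]methanone
Product: 9 [(1S)-2-(but-3-en-1-yl)-1-methylcyclohexa-2,5-dien-1-yl][(2S)-2-(methoxymethyl)pyrrolidin-1-yl]methanone, via potassium amide enolate 8 (not isolated)
Conditions: K (2.3 equiv), t-BuOH (1.0 equiv), NH3/THF, −78 °C; piperylene; MeI (2 equiv), −78 °C; solid NH4Cl, then warm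
Reagents that add atoms: iodomethane (CI)
Why: Birch reductive alkylation: two electrons from K and one proton from t-BuOH (delivered to C8, para to the amide) turn the benzamide into the cross-conjugated potassium amide enolate 8, and MeI then alkylates its ipso carbon C5, forming C5–C14. The closest known reaction type is the reductive alkylation of 2-alkylbenzamides of prolinol ethers. No ring is closed. The new quaternary stereocentre C5 is controlled by the auxiliary: allylic strain with the ortho chain fixes the enolate geometry, and the methoxymethyl arm, chelated to potassium, covers one face, so that MeI should enter from the other. The step needs alkylation at C5 instead of C6, C8 or C10 and a 1,4-diene that is neither conjugated nor over-reduced; the amide enolate secures the first, the single proton equivalent at −78 °C the second, and the isolated terminal alkene is inert to dissolving metal.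

Step 4
Reactants: 9 [(1S)-2-(but-3-en-1-yl)-1-methylcyclohexa-2,5-dien-1-yl][(2S)-2-(methoxymethyl)pyrrolidin-1-yl]methanone
Product: 11 1-[(1S)-2-(but-3-en-1-yl)-1-methylcyclohexa-2,5-dien-1-yl]ethan-1-one, via lithium hemiaminal alkoxide 10 (not isolated)
Conditions: MeLi (3 equiv), THF, −78 → 0 °C; aq. NH4Cl
Reagents that add atoms: methyllithium ([Li]C)
Why: Nucleophilic addition of the small MeLi to the tertiary amide, helped by lithium chelation to the methoxymethyl arm, gives a tetrahedral adduct that is stable until work-up and then collapses to the methyl ketone with release of the auxiliary (ketone synthesis from a tertiary amide); C5 carries no hydrogen and cannot epimerize.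

Step 5
Reactants: 11 1-[(1S)-2-(but-3-en-1-yl)-1-methylcyclohexa-2,5-dien-1-yl]ethan-1-one
Product: 12 (6R)-1-(but-3-en-1-yl)-6-methyl-6-(prop-1-en-2-yl)cyclohexa-1,4-diene
Conditions: Ph3PCH3Br, KOt-Bu, toluene, 80 °C
Reagents that add atoms: methyltriphenylphosphonium bromide (C[P+](c1ccccc1)(c1ccccc1)c1ccccc1.[Br-])
Why: Wittig methylenation with the unstabilised ylide Ph3P=CH2, which reacts even with methyl ketones next to a quaternary carbon; no stereocentre is touched.

Step 6
Reactants: 12 (6R)-1-(but-3-en-1-yl)-6-methyl-6-(prop-1-en-2-yl)cyclohexa-1,4-diene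
Product: 13 (4R)-3-(but-3-en-1-yl)-4-methyl-4-(prop-1-en-2-yl)cyclohexa-2,5-dien-1-one
Conditions: Rh2(cap)4 (dirhodium tetracaprolactamate, 1 mol %), t-BuOOH (70% aq., 5 equiv), K2CO3 (0.5 equiv), CH2Cl2, rt
Reagents that add atoms: tert-butyl hydroperoxide (CC(C)(C)OO)
Why: Radical allylic oxidation by t-BuOO radicals generated on the dirhodium catalyst: the doubly allylic C8–H is by far the weakest C–H bond, the pentadienyl radical is oxygenated at C8 because both termini (C6 next to the quaternary carbon, fully substituted C10) are shielded, and the mixed peroxide collapses to the ketone; the same conversion of 1,1-disubstituted cyclohexa-2,5-dienes into 4,4-disubstituted cyclohexadienones is known with chromium-based t-BuOOH oxidations.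

Step 7
Reactants: 13 (4R)-3-(but-3-en-1-yl)-4-methyl-4-(prop-1-en-2-yl)cyclohexa-2,5-dien-1-one
Product: 14 (4aR)-4a,5-dimethyl-7,8-dihydronaphthalen-2(4aH)-one
Conditions: (H2IMes)(PCy3)Cl2Ru=CHPh (second-generation Grubbs catalyst, 5 mol %), CH2Cl2, 40 °C
Reagents that add atoms: none
Why: Ring-closing metathesis: the catalyst loads on the monosubstituted alkene and closes ring A onto the 1,1-disubstituted alkene (six-membered ring, trisubstituted C3=C4, ethene lost), while the electron-poor dienone alkenes do not take part.

Step 8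
Reactants: 14 (4aR)-4a,5-dimethyl-7,8-dihydronaphthalen-2(4aH)-one
Product: 15 3α,4α-epoxy-11,12,13-trinoreremophila-6,9-dien-8-one (oxirane trans to C14)
Conditions: mCPBA, NaHCO3, CH2Cl2, 0 °C
Reagents that add atoms: 3-chloroperoxybenzoic acid (OOC(=O)c1cccc(Cl)c1)
Why: Prilezhaev epoxidation is chemoselective for the only electron-rich alkene (C3=C4), the two enone alkenes being deactivated; attack anti to the axial C14 methyl should give the 3α,4α-epoxide, whose configuration is not carried into later compounds.

Step 9
Reactants: 15 3α,4α-epoxy-11,12,13-trinoreremophila-6,9-dien-8-one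
Product: 17 (4aR,5R)-4a,5-dimethyl-4a,5,7,8-tetrahydronaphthalene-2,6-dione (C15 β), via 4α-methyl epimer 16 (not isolated)
Conditions: BF3·OEt2 (0.3 equiv), CH2Cl2, −78 → −30 °C; then DBU (0.2 equiv), rt
Reagents that add atoms: none
Why: Meinwald rearrangement: BF3 opens the epoxide at tertiary C4 and a 1,2-hydride shift from C3 gives the C3 ketone (a shift from C5 would leave a cation flanked by two enone carbons and is not expected), after which DBU equilibrates C4 through the enol to the equatorial 4β-methyl epimer, which should be favoured because it avoids the syn-axial contact with C2–H and the clash with C6–H of the axial epimer (the stable arrangement in 4-methyl-3-ketones with an angular methyl, such as friedelin).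

Step 10
Reactants: 17 (4aR,5R)-4a,5-dimethyl-4a,5,7,8-tetrahydronaphthalene-2,6-dione
Product: 18 7-iodo-11,12,13-trinoreremophila-6,9-diene-3,8-dione (4β,5β-dimethyl)
Conditions: I2 (2 equiv), pyridine/CH2Cl2 (1:1), rt
Reagents that add atoms: iodine (II)
Why: α-Iodination of an enone by conjugate addition of pyridine, iodination of the enolate and elimination; only C6 is an open β-carbon (C10 is fully substituted), so iodine should enter at C7, and the saturated C3 ketone is not enolised by pyridine.

Step 11
Reactants: 18 7-iodo-11,12,13-trinoreremophila-6,9-diene-3,8-dione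
Product: 19 7-iodo-11,12,13-trinoreremophila-6,9-diene-3β,8-diol (C8 epimers)
Conditions: NaBH4 (3 equiv), CeCl3·7H2O (1.5 equiv), MeOH, −78 → −20 °C
Reagents that add atoms: none
Why: Luche conditions reduce the dienone carbonyl 1,2 and the C3 ketone by equatorial hydride attack from the α-face, the axial approach being blocked by the syn-axial C14 methyl, so that the axial 3β-alcohol should result; the C8 carbinol forms as an epimer mixture that is removed in step 13.

Step 12
Reactants: 19 7-iodo-11,12,13-trinoreremophila-6,9-diene-3β,8-diol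
Product: 21 eremophila-6,9-diene-3β,8,11-triol (C8 epimers), via trilithio dialkoxide vinyllithium 20 (not isolated)
Conditions: t-BuLi (4.4 equiv), THF/Et2O, −78 °C; acetone (6 equiv), −78 → −40 °C; aq. NH4Cl (no acid contact)
Reagents that add atoms: acetone (CC(C)=O)
Why: After deprotonation of both hydroxyls, iodine–lithium exchange gives the vinyllithium, which adds 1,2 to acetone (organolithium addition to a ketone); ring B carries no carbonyl at this stage, which is why the dienone was reduced first.

Step 13
Reactants: 21 eremophila-6,9-diene-3β,8,11-triol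
Product: 22 3β,11-dihydroxyeremophila-6,9-dien-8-one
Conditions: MnO2 (activated, excess), CH2Cl2, rt
Reagents that add atoms: none
Why: MnO2 oxidises only allylic alcohols: the doubly allylic C8 carbinol returns to the cross-conjugated dienone, while the saturated secondary C3 alcohol and the tertiary C11 alcohol are left.

Step 14
Reactants: 23 prop-2-yn-1-ol
Product: 25 (Z)-3-iodo-2-methylprop-2-en-1-ol, via alkenylmagnesium alkoxide chelate 24 (not isolated)
Conditions: MeMgBr (2.5 equiv), CuI (10 mol %), THF/Et2O, −10 °C → rt; then I2, −40 → 0 °C; aq. NH4Cl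
Reagents that add atoms: methylmagnesium bromide (C[Mg]Br); iodine (II)
Why: CuI-catalysed anti-carbomagnesiation of the propargylic magnesium alkoxide: methyl is delivered to C2 and magnesium to C3 inside a five-membered chelate, so that magnesium, and after iodinolysis with retention iodine, is cis to the CH2O group (Z).

Step 15
Reactants: 25 (Z)-3-iodo-2-methylprop-2-en-1-ol
Product: 27 (Z)-3-iodo-2-methylprop-2-enoic acid, via (Z)-3-iodo-2-methylprop-2-enal 26 (not isolated)
Conditions: MnO2, CH2Cl2, rt, dark; filter; then NaClO2, NaH2PO4, 2-methylbut-2-ene, t-BuOH/H2O, 0 °C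
Reagents that add atoms: sodium chlorite ([Na+].[O-]Cl=O)
Why: Allylic oxidation with MnO2 to the enal and Pinnick oxidation to the acid; the enal is not isolated so that it has no chance to isomerise, and neither oxidant touches the vinyl iodide.

Step 16
Reactants: 27 (Z)-3-iodo-2-methylprop-2-enoic acid
Product: 28 (Z)-2-methyl-3-(methylsulfanyl)prop-2-enoic acid
Conditions: NaSMe (2.5 equiv), CuI (10 mol %), DMF, 50 °C; then aq. HCl
Reagents that add atoms: sodium methanethiolate ([Na+].[S-]C)
Why: Copper-catalysed C–S coupling of a vinyl iodide with a thiolate (Ullmann-type), assisted by the cis carboxylate, goes with retention of the alkene geometry; as its carboxylate the product is protected against thiolate addition and Z/E scrambling.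

Step 17
Reactants: 22 3β,11-dihydroxyeremophila-6,9-dien-8-one; 28 (Z)-2-methyl-3-(methylsulfanyl)prop-2-enoic acid
Product: 29 (4aR,5R,6R)-3-(2-hydroxypropan-2-yl)-4a,5-dimethyl-2-oxo-2,4a,5,6,7,8-hexahydronaphthalen-6-yl (2Z)-2-methyl-3-(methylsulfanyl)prop-2-enoate
Conditions: PPh3 (2 equiv), DIAD (2 equiv), THF, 0 °C → rt
Reagents that add atoms: none
Why: Mitsunobu esterification: the axial C3 hydroxyl is activated as an alkoxyphosphonium ion and displaced by the carboxylate with inversion (SN2) to the equatorial 3α-ester, the tertiary C11 alcohol cannot react, and the acid is used as a nucleophile without acyl activation, so its Z geometry is kept.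

**Compound list**

1 | 2-methylbenzoic acid | Cc1ccccc1C(=O)O | starting material
2 | allyl bromide | C=CCBr | starting material
3 | lithium 2-(lithiomethyl)benzoate (toluate dianion) | [Li+].[Li+].[CH2-]c1ccccc1C(=O)[O-] | intermediate (not isolated)
4 | 2-(but-3-en-1-yl)benzoic acid | C=CCCc1ccccc1C(=O)O | intermediate
5 | (S)-2-(methoxymethyl)pyrrolidine | COC[C@@H]1CCCN1 | starting material
6 | 2-(but-3-en-1-yl)benzoyl chloride | C=CCCc1ccccc1C(=O)Cl | intermediate (not isolated)
7 | [2-(but-3-en-1-yl)phenyl][(2S)-2-(methoxymethyl)pyrrolidin-1-yl]methanone | C=CCCc1ccccc1C(=O)N1CCC[C@H]1COC | intermediate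
8 | potassium amide enolate of the 1,4-dihydro amide (C5 enolate, C8 protonated) | C=CCCC1=CCC=CC1=C([O-])N1CCC[C@H]1COC.[K+] | intermediate (not isolated)
9 | [(1S)-2-(but-3-en-1-yl)-1-methylcyclohexa-2,5-dien-1-yl][(2S)-2-(methoxymethyl)pyrrolidin-1-yl]methanone | C=CCCC1=CCC=C[C@]1(C)C(=O)N1CCC[C@H]1COC | intermediate
10 | lithium 1-[(1S)-2-(but-3-en-1-yl)-1-methylcyclohexa-2,5-dien-1-yl]-1-[(2S)-2-(methoxymethyl)pyrrolidin-1-yl]ethan-1-olate | C=CCCC1=CCC=C[C@]1(C)C(C)([O-])N1CCC[C@H]1COC.[Li+] | intermediate (not isolated)
11 | 1-[(1S)-2-(but-3-en-1-yl)-1-methylcyclohexa-2,5-dien-1-yl]ethan-1-one | C=CCCC1=CCC=C[C@]1(C)C(C)=O | intermediate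
12 | (6R)-1-(but-3-en-1-yl)-6-methyl-6-(prop-1-en-2-yl)cyclohexa-1,4-diene | C=CCCC1=CCC=C[C@]1(C)C(C)=C | intermediate
13 | (4R)-3-(but-3-en-1-yl)-4-methyl-4-(prop-1-en-2-yl)cyclohexa-2,5-dien-1-one | C=CCCC1=CC(=O)C=C[C@]1(C)C(C)=C | intermediate
14 | (4aR)-4a,5-dimethyl-7,8-dihydronaphthalen-2(4aH)-one | CC1=CCCC2=CC(=O)C=C[C@]12C | intermediate
15 | 3α,4α-epoxy-11,12,13-trinoreremophila-6,9-dien-8-one (oxirane trans to C14) | O1[C@@H]2CCC3=CC(=O)C=C[C@]3(C)[C@]12C | intermediate
16 | (4aR,5S)-4a,5-dimethyl-4a,5,7,8-tetrahydronaphthalene-2,6-dione (C15 α, trans to C14) | O=C1CCC2=CC(=O)C=C[C@]2(C)[C@@H]1C | intermediate (not isolated)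
17 | (4aR,5R)-4a,5-dimethyl-4a,5,7,8-tetrahydronaphthalene-2,6-dione (C15 β, cis to C14) | O=C1CCC2=CC(=O)C=C[C@]2(C)[C@H]1C | intermediate
18 | 7-iodo-11,12,13-trinoreremophila-6,9-diene-3,8-dione (4β,5β-dimethyl) | O=C1CCC2=CC(=O)C(I)=C[C@]2(C)[C@H]1C | intermediate
19 | 7-iodo-11,12,13-trinoreremophila-6,9-diene-3β,8-diol (axial 3-OH cis to both methyls; C8 epimers) | O[C@H]1CCC2=CC(O)C(I)=C[C@]2(C)[C@H]1C | intermediate
20 | 3,8-dilithium alkoxide of the 7-lithio diene diol | [Li]O[C@H]1CCC2=CC(O[Li])C([Li])=C[C@]2(C)[C@H]1C | intermediate (not isolated)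
21 | eremophila-6,9-diene-3β,8,11-triol (C8 epimers) | O[C@H]1CCC2=CC(O)C(C(C)(C)O)=C[C@]2(C)[C@H]1C | intermediate
22 | 3β,11-dihydroxyeremophila-6,9-dien-8-one | O[C@H]1CCC2=CC(=O)C(C(C)(C)O)=C[C@]2(C)[C@H]1C | intermediate
23 | prop-2-yn-1-ol | C#CCO | starting material
24 | bromomagnesium (Z)-3-(bromomagnesio)-2-methylprop-2-en-1-olate | Br[Mg]/C=C(/C)CO[Mg]Br | intermediate (not isolated)
25 | (Z)-3-iodo-2-methylprop-2-en-1-ol | I/C=C(/C)CO | intermediate
26 | (Z)-3-iodo-2-methylprop-2-enal | I/C=C(/C)C=O | intermediate (not isolated)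
27 | (Z)-3-iodo-2-methylprop-2-enoic acid | I/C=C(/C)C(=O)O | intermediate
28 | (Z)-2-methyl-3-(methylsulfanyl)prop-2-enoic acid | CS/C=C(/C)C(=O)O | intermediate
29 | (4aR,5R,6R)-3-(2-hydroxypropan-2-yl)-4a,5-dimethyl-2-oxo-2,4a,5,6,7,8-hexahydronaphthalen-6-yl (2Z)-2-methyl-3-(methylsulfanyl)prop-2-enoate | CS/C=C(/C)C(=O)O[C@@H]1CCC2=CC(=O)C(C(C)(C)O)=C[C@]2(C)[C@H]1C | target

**Step count**

Total: 17 steps. Longest linear sequence: 14 steps (steps 1–13 and 17); steps 14–16 make the acid 28.

**Steps most likely to fail**

Step 3 (key step). The auxiliary may steer MeI to the opposite enolate face for this ortho chain, so that the C5 epimer predominates. The fallback runs the antipodal auxiliary series; it sets out from acid 4 and returns at ketone 11. Acid chloride 6 is coupled with (R)-2-(methoxymethyl)pyrrolidine (COC[C@H]1CCCN1) to [2-(but-3-en-1-yl)phenyl][(2R)-2-(methoxymethyl)pyrrolidin-1-yl]methanone F1. K/NH3/t-BuOH gives its potassium amide enolate F2, which MeI methylates to [(1S)-2-(but-3-en-1-yl)-1-methylcyclohexa-2,5-dien-1-yl][(2R)-2-(methoxymethyl)pyrrolidin-1-yl]methanone F3. MeLi converts F3 through the lithium hemiaminal alkoxide F4 into 11, the auxiliary being lost there.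

Step 9. The C4 cation may lose a proton from C15 or trigger ring contraction by C2 migration instead of the hydride shift, and the C4 equilibration may leave much of the axial epimer. The fallback sets C4 kinetically by hydrogenation; it sets out from epoxide 15 and returns at 17. TMSOTf/2,6-lutidine, then DBU, isomerises the epoxide (proton loss from C15) to the allyl silyl ether 3α-(trimethylsilyloxy)-11,12,13-trinoreremophila-4(15),6,9-trien-8-one F5. K2CO3/MeOH frees the allylic alcohol 3α-hydroxy-11,12,13-trinoreremophila-4(15),6,9-trien-8-one F6. H2 (1 atm) with RhCl(PPh3)3 in benzene should add to the exocyclic methylene on the α-face, anti to C14, giving 3α-hydroxy-11,12,13-trinoreremophila-6,9-dien-8-one (4β-methyl) F7. Dess–Martin periodinane oxidises F7 to 17, so the rest of the route is unchanged.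

Step 17. The activated axial alcohol may eliminate through the anti-periplanar C4–H to the C3=C4 alkene, or the hindered hydroxyl may not be activated, before the weakly acidic thioacrylic acid substitutes. The fallback separates inversion from acylation; it sets out from 22 and returns at 29. Mitsunobu inversion with the more acidic 4-nitrobenzoic acid (PPh3, DIAD) gives 11-hydroxy-8-oxoeremophila-6,9-dien-3α-yl 4-nitrobenzoate F8. K2CO3/MeOH releases 3α,11-dihydroxyeremophila-6,9-dien-8-one F9. The now equatorial secondary alcohol of F9 is esterified with 28 (EDC·HCl, DMAP, CH2Cl2, 0 °C) with retention to 29.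

**Further compounds**

F1 | step 3 | [2-(but-3-en-1-yl)phenyl][(2R)-2-(methoxymethyl)pyrrolidin-1-yl]methanone | C=CCCc1ccccc1C(=O)N1CCC[C@@H]1COC
F2 | step 3 | potassium amide enolate of the 1,4-dihydro form of F1 | C=CCCC1=CCC=CC1=C([O-])N1CCC[C@@H]1COC.[K+]
F3 | step 3 | [(1S)-2-(but-3-en-1-yl)-1-methylcyclohexa-2,5-dien-1-yl][(2R)-2-(methoxymethyl)pyrrolidin-1-yl]methanone | C=CCCC1=CCC=C[C@]1(C)C(=O)N1CCC[C@@H]1COC
F4 | step 3 | lithium hemiaminal alkoxide from F3 and MeLi | C=CCCC1=CCC=C[C@]1(C)C(C)([O-])N1CCC[C@@H]1COC.[Li+]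
F5 | step 9 | 3α-(trimethylsilyloxy)-11,12,13-trinoreremophila-4(15),6,9-trien-8-one | C[Si](C)(C)O[C@@H]1CCC2=CC(=O)C=C[C@]2(C)C1=C
F6 | step 9 | 3α-hydroxy-11,12,13-trinoreremophila-4(15),6,9-trien-8-one | O[C@@H]1CCC2=CC(=O)C=C[C@]2(C)C1=C
F7 | step 9 | 3α-hydroxy-11,12,13-trinoreremophila-6,9-dien-8-one (4β-methyl) | O[C@@H]1CCC2=CC(=O)C=C[C@]2(C)[C@H]1C
F8 | step 17 | 11-hydroxy-8-oxoeremophila-6,9-dien-3α-yl 4-nitrobenzoate | O=C(O[C@@H]1CCC2=CC(=O)C(C(C)(C)O)=C[C@]2(C)[C@H]1C)c1ccc(cc1)[N+](=O)[O-]
F9 | step 17 | 3α,11-dihydroxyeremophila-6,9-dien-8-one | O[C@@H]1CCC2=CC(=O)C(C(C)(C)O)=C[C@]2(C)[C@H]1C
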